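**Retrosynthetic overview**
1. Core: aniline 1 (benzene ring bought) and Meldrum's acid 2 give, via malonamic acid 3, hydroxyquinolinone 4; this pyridone ring is the only ring of the target that is built. O-Methylation then gives 5.
2. Side chain: L-malic acid 6 supplies the single stereocenter and is taken through dioxolanone acid 7 and hydroxy acid 8 to hydroxylactone 9; both small rings are temporary.
3. Key disconnection: 9 is opened in the flask to carboxylate 10, and its radical forms the C3–CH2 bond of target 11 in a last, visible-light decarboxylative C–H alkylation of 5. The diol is never protected.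

Assumption: 2,4-dimethoxy-N-methylaniline 1 is taken as a catalog building block.

**Step 1**
Reactants: 1 2,4-dimethoxy-N-methylaniline; 2 Meldrum's acid (2,2-dimethyl-1,3-dioxane-4,6-dione)
Product: 4 4-hydroxy-6,8-dimethoxy-1-methylquinolin-2(1H)-one, via 3-[(2,4-dimethoxyphenyl)(methyl)amino]-3-oxopropanoic acid 3 (not isolated)
Conditions: 2 (1.1 equiv), toluene, 90 °C, 3 h; evaporate; Eaton's reagent (7.7 wt% P2O5 in MeSO3H, as solvent), 70 °C, 3 h; ice water, filter
Reagents that add atoms: none
Why: Meldrum's acid acylates the secondary aniline with loss of acetone, and the malonamic acid then closes the pyridone ring by intramolecular Friedel–Crafts acylation (Eaton's reagent cyclodehydration) at the only free position ortho to nitrogen; no stereocenter is involved.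

**Step 2**
Reactants: 4 4-hydroxy-6,8-dimethoxy-1-methylquinolin-2(1H)-one
Product: 5 4,6,8-trimethoxy-1-methylquinolin-2(1H)-one
Conditions: Me2SO4 (1.3 equiv), K2CO3 (2 equiv), acetone, reflux, 6 h
Reagents that add atoms: dimethyl sulfate, COS(=O)(=O)OC
Why: Williamson-type O-methylation of the vinylogous acid with a hard methylating agent and K2CO3 favors oxygen over C3, and nitrogen is already methylated.

**Step 3**
Reactants: 6 L-malic acid, (S)-2-hydroxybutanedioic acid
Product: 7 2-[(4S)-2,2-dimethyl-5-oxo-1,3-dioxolan-4-yl]acetic acid
Conditions: 2,2-dimethoxypropane (neat, excess), p-toluenesulfonic acid monohydrate (2 mol%), rt, 3 h; crystallize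
Reagents that add atoms: 2,2-dimethoxypropane, COC(C)(C)OC
Why: Acid-catalysed transketalization closes the five-membered dioxolanone on the alpha-hydroxy acid unit and leaves the CH2CO2H group free; the stereocenter bought in 6 is not touched.

**Step 4**
Reactants: 7 2-[(4S)-2,2-dimethyl-5-oxo-1,3-dioxolan-4-yl]acetic acid
Product: 9 (4S)-4-hydroxy-5,5-dimethyloxolan-2-one, via (S)-3,4-dihydroxy-4-methylpentanoic acid 8 (not isolated)
Conditions: MeMgBr (5 equiv), THF, −20 °C to rt, 3 h; then 2 M HCl to pH 1, rt, 2 h; EtOAc extraction
Reagents that add atoms: methylmagnesium bromide, C[Mg]Br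
Why: The magnesium carboxylate is inert, so double Grignard addition goes only to the activated dioxolanone carbonyl (ester-to-tertiary-alcohol addition) and builds the CMe2OH group, and acid work-up lactonizes the gamma-hydroxy acid; the stereocenter is carried over from 6 because no bond to it is broken.

**Step 5**
Reactants: 5 4,6,8-trimethoxy-1-methylquinolin-2(1H)-one; 9 (4S)-4-hydroxy-5,5-dimethyloxolan-2-one
Product: 11 4,6,8-trimethoxy-1-methyl-3-[(2S)-2,3-dihydroxy-3-methylbutyl]quinolin-2(1H)-one, via cesium (S)-3,4-dihydroxy-4-methylpentanoate 10 (not isolated)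
Conditions: 9 (3 equiv), CsOH·H2O (3 equiv), MeCN/H2O 9:1, 0 °C to rt, 1 h; then 5 (1 equiv), 2,4,5,6-tetrakis(carbazol-9-yl)isophthalonitrile (4CzIPN, 2 mol%), Co(dmgH)2(py)Cl (5 mol%), Ar, 450 nm LEDs, 30 °C, 24 h
Reagents that add atoms: cesium hydroxide monohydrate, [Cs+].[OH-].O (its atoms enter intermediate 10 and leave again with the carboxyl group; none stay in 11)
Why: Proposed new method: dehydrogenative decarboxylative C3–H alkylation of a 4-alkoxyquinolin-2-one by an unprotected dihydroxy carboxylate; excited 4CzIPN (about +1.35 V vs SCE) oxidizes 10, loss of CO2 gives the primary radical •CH2–CH(OH)–CMe2OH, which adds to the unsubstituted C3 because this creates a tertiary alpha-methoxy benzylic radical at C4, and the cobaloxime (brought to divalent cobalt by the photocatalyst radical anion) removes the C3 hydrogen atom, restores the quinolinone and releases H2, so no chemical oxidant meets the free diol; the stereocenter sits beta to the radical carbon, never reacts and is carried over from L-malic acid unchanged; the closest known reaction types are the photoredox/cobaloxime decarboxylative Heck-type alkylation of vinyl arenes with hydrogen evolution and the radical C3–H alkylation of coumarins and quinoxalin-2-ones.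

**Compound list**
1 | 2,4-dimethoxy-N-methylaniline | CNc1ccc(OC)cc1OC | starting material
2 | Meldrum's acid (2,2-dimethyl-1,3-dioxane-4,6-dione) | CC1(C)OC(=O)CC(=O)O1 | starting material
3 | 3-[(2,4-dimethoxyphenyl)(methyl)amino]-3-oxopropanoic acid | CN(C(=O)CC(O)=O)c1ccc(OC)cc1OC | intermediate
4 | 4-hydroxy-6,8-dimethoxy-1-methylquinolin-2(1H)-one | COc1cc(OC)c2c(c1)c(O)cc(=O)n2C | intermediate
5 | 4,6,8-trimethoxy-1-methylquinolin-2(1H)-one | COc1cc(OC)c2c(c1)c(OC)cc(=O)n2C | intermediate
6 | L-malic acid, (S)-2-hydroxybutanedioic acid | OC(=O)C[C@H](O)C(O)=O | starting material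
7 | 2-[(4S)-2,2-dimethyl-5-oxo-1,3-dioxolan-4-yl]acetic acid | OC(=O)C[C@@H]1OC(C)(C)OC1=O | intermediate
8 | (S)-3,4-dihydroxy-4-methylpentanoic acid | OC(=O)C[C@H](O)C(C)(C)O | intermediate
9 | (4S)-4-hydroxy-5,5-dimethyloxolan-2-one | O=C1C[C@H](O)C(C)(C)O1 | intermediate
10 | cesium (S)-3,4-dihydroxy-4-methylpentanoate | [Cs+].[O-]C(=O)C[C@H](O)C(C)(C)O | intermediate
11 | 4,6,8-trimethoxy-1-methyl-3-[(2S)-2,3-dihydroxy-3-methylbutyl]quinolin-2(1H)-one | COc1cc(OC)c2c(c1)c(OC)c(C[C@H](O)C(C)(C)O)c(=O)n2C | target

**Step count and risks**
Total steps: 5. Longest linear sequence: 3 steps (6 to 7 to 9 to 11; the branch 1 to 4 to 5 to 11 is equally long).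

Most likely to fail, in this order:

1. Step 5 (proposed new method). The nucleophilic primary radical may add too slowly to the electron-rich C3, so that the cobaloxime dehydrogenates the radical instead; the excess of 10 is there to cover this loss. The photocatalyst may also oxidize the dimethoxy-substituted ring of 5 reversibly and slow the reaction. Fallback with known chemistry, setting out from 5 and 9 and coming back at 11: 5 is brominated at its most nucleophilic carbon with N-bromosuccinimide (1.05 equiv, MeCN, 0 °C) to give 3-bromo-4,6,8-trimethoxy-1-methylquinolin-2(1H)-one F1. F1 is then joined to carboxylate 10 (made from 9 and CsOH·H2O as before) by nickel/iridium dual photoredox decarboxylative arylation: NiCl2·glyme (10 mol%), 4,4'-di-tert-butyl-2,2'-bipyridine (15 mol%), Ir[dF(CF3)ppy]2(dtbbpy)PF6 (2 mol%), DMF, 450 nm LEDs, rt. This gives 11 directly, and the bond is still made under light with the same chiral-pool fragment.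

2. Step 4. The magnesium carboxylate of 7 may be poorly soluble, and the dioxolanone may be partly enolized by the Grignard reagent, which would lower yield or optical purity. Fallback, setting out from 6 and coming back at 9: L-malic acid is treated with trifluoroacetic anhydride (neat, 0 °C to rt) and then methanol. This opens the cyclic anhydride at the carbonyl next to the oxygen-bearing carbon and gives the 1-monomethyl ester (S)-3-hydroxy-4-methoxy-4-oxobutanoic acid F2. MeMgBr (4.5 equiv, THF, 0 °C to rt) then adds twice to the only ester of the alkoxide carboxylate dianion, which cannot enolize easily, and work-up with 2 M HCl closes lactone 9.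

3. Step 1. The ring carbon that must be acylated is meta to both methoxy groups, and methanesulfonic anhydride in Eaton's reagent can sulfonylate the electron-rich ring. Fallback, setting out from 1 and coming back at 4: 1 is heated with bis(2,4,6-trichlorophenyl) malonate (1.0 equiv) in diphenyl ether at 200–220 °C. This first gives the aryl malonamate 2,4,6-trichlorophenyl 3-[(2,4-dimethoxyphenyl)(methyl)amino]-3-oxopropanoate F3 (not isolated). F3 loses trichlorophenol to an acylketene that closes thermally onto the ring, a neutral pathway that avoids strong acid altogether, and 4 crystallizes on cooling and dilution with hexane.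

**Further compounds**
F1 | step 5 | 3-bromo-4,6,8-trimethoxy-1-methylquinolin-2(1H)-one | COc1cc(OC)c2c(c1)c(OC)c(Br)c(=O)n2C
F2 | step 4 | (S)-3-hydroxy-4-methoxy-4-oxobutanoic acid | OC(=O)C[C@H](O)C(=O)OC
F3 | step 1 | 2,4,6-trichlorophenyl 3-[(2,4-dimethoxyphenyl)(methyl)amino]-3-oxopropanoate | CN(C(=O)CC(=O)Oc1c(Cl)cc(Cl)cc1Cl)c1ccc(OC)cc1OC
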